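**Plan**

1. Retrosynthesis: the four aryl C–Br bonds and the two phenolic O–H groups are unveiled last (ortho-bromination after O-demethylation). The exocyclic C5=CH bond is traced back to a C5–H butenolide, dehydrogenated through its 2-silyloxyfuran.
2. The butenolide ring (O1, C2, C3, C4, C5) is then cut at O1–C5 and at C4–aryl. C3, C4 and C5 are the three carbons of an allene and C2 is its carboxyl carbon, so an aryl iodide can be delivered to the central carbon C4 while the carboxyl oxygen closes on C5.
3. The allenoic acid is cut at the allene double bond next to the carboxyl group, into a ketene (from 3-(4-methoxyphenyl)propanoyl chloride) and a stabilised phosphorus ylide.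
4. Forward: acid chloride, ketene Wittig allenation, saponification, arylative lactonisation (the only ring; 4-iodoanisole is joined here), C5 dehydrogenation, demethylation, fourfold bromination. The chain is linear.
5. Stereochemistry: the only stereo-element of the target, the Z exocyclic alkene, arises in the HBr elimination of step 6 under thermodynamic control (the E isomer would press the benzylidene aryl against the C4 aryl). The racemic C5 centre made in step 4 is erased there.

Key step: step 4

Remark: the allene and every butenolide that still carries an sp3 C5 are racemic, and no enantiocontrol is sought because C5 ends as an sp2 carbon; species that exist only until aqueous work-up (the lithium carboxylate of the saponification, the aryloxyboron species of the demethylation) are treated as forms of the product.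

Step 1
Reactants: 1 3-(4-methoxyphenyl)propanoic acid
Product: 2 3-(4-methoxyphenyl)propanoyl chloride
Conditions: (COCl)2, DMF (catalytic), CH2Cl2, 0 °C to rt; concentrate and use crude
Reagents that add atoms: oxalyl chloride, ClC(=O)C(=O)Cl
Why: Acyl chloride formation with oxalyl chloride under DMF catalysis is routine for arylpropanoic acids, and the anisole ring is inert in the absence of a Lewis acid.

Step 2
Reactants: 2 3-(4-methoxyphenyl)propanoyl chloride; 3 ethyl (triphenylphosphoranylidene)acetate
Product: 5 ethyl 5-(4-methoxyphenyl)penta-2,3-dienoate (racemic), via (4-methoxybenzyl)ketene 4 (not isolated)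
Conditions: Et3N, CH2Cl2, 0 °C to rt (slow addition of 2)
Reagents that add atoms: none
Why: Et3N dehydrochlorinates 2 to the monosubstituted ketene, whose carbonyl group should undergo Wittig olefination with the stabilised ylide faster than the ketene dimerises, giving the 2,3-dienoate (ketene Wittig allenation driven by formation of triphenylphosphine oxide).

Step 3
Reactants: 5 ethyl 5-(4-methoxyphenyl)penta-2,3-dienoate
Product: 6 5-(4-methoxyphenyl)penta-2,3-dienoic acid (racemic)
Conditions: LiOH, THF/H2O, 0 °C to rt; then 1 M HCl, 0 °C
Reagents that add atoms: lithium hydroxide (LiOH), [Li+].[OH-]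
Why: Saponification of 2,3-allenoates with cold aqueous LiOH is the standard entry to 2,3-allenoic acids, and low temperature with short contact time should hold back prototropic isomerisation to the alkynoate or the 2,4-dienoate.

Step 4
Reactants: 6 5-(4-methoxyphenyl)penta-2,3-dienoic acid; 7 4-iodoanisole
Product: 8 5-(4-methoxybenzyl)-4-(4-methoxyphenyl)furan-2(5H)-one (racemic)
Conditions: 7 (1.1 equiv), Pd(PPh3)4 (5 mol %), Ag2CO3 (10 mol %), K2CO3 (2 equiv), MeCN, 70 °C, argon
Reagents that add atoms: none
Why: Oxidative addition of zerovalent palladium from Pd(PPh3)4 into the C–I bond of 7 gives a divalent arylpalladium iodide that Ag2CO3 turns into a more electrophilic cationic complex, which carbopalladates the allene of the carboxylate of 6 with the aryl group going to the central carbon (lactone C4) to leave a π-allylpalladium spanning C3–C5; the carboxylate oxygen then displaces palladium at C5 and returns zerovalent palladium, and the alternative order (anti-oxypalladation of the distal double bond followed by C–C reductive elimination) ends at the same product. The closest known reaction type is the palladium/silver co-catalysed coupling–cyclisation of 2,3-allenoic acids with aryl halides to 4-aryl-2(5H)-furanones. The single ring closes by O1–C5 bond formation in a 5-endo-trig mode with respect to the distal allene double bond, the retained C3=C4 double bond lying inside the new five-membered lactone. C5 becomes a stereocentre without any controlling element (racemic allene, achiral catalyst), which is accepted because step 6 makes it trigonal. The step needs the aryl group on C4 and oxygen on C5: aryl transfer to the sp carbon is the intrinsic regiochemistry of allene carbopalladation, and the carboxylate can reach only the distal terminus through a five-membered transition state, attack at C3 requiring an α-lactone. K2CO3 keeps the acid ionised and takes up HI, and holding 7 near one equivalent should limit a second arylation at the acidic C5–H of 8.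

Step 5
Reactants: 8 5-(4-methoxybenzyl)-4-(4-methoxyphenyl)furan-2(5H)-one
Product: 9 tert-butyl{[5-(4-methoxybenzyl)-4-(4-methoxyphenyl)furan-2-yl]oxy}dimethylsilane
Conditions: TBSOTf, Et3N, CH2Cl2, 0 °C; pentane extraction, cold NaHCO3 wash, used without chromatography
Reagents that add atoms: tert-butyldimethylsilyl trifluoromethanesulfonate, CC(C)(C)[Si](C)(C)OS(=O)(=O)C(F)(F)F
Why: Soft enolisation, in which O-silylation of the lactone carbonyl acidifies the C5–H that Et3N then removes, should give the aromatic 2-silyloxyfuran, the standard silyl dienol ether formation of 4-aryl butenolides.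

Step 6
Reactants: 9 tert-butyl{[5-(4-methoxybenzyl)-4-(4-methoxyphenyl)furan-2-yl]oxy}dimethylsilane
Product: 11 (Z)-5-(4-methoxybenzylidene)-4-(4-methoxyphenyl)furan-2(5H)-one, via 5-bromobutenolide 10 (not isolated)
Conditions: NBS (1.0 equiv), THF, −78 °C; then DBU, −78 °C to rt
Reagents that add atoms: none
Why: NBS should brominate the silyloxyfuran at its vinylogous terminus C5 (γ-halogenation of a silyl dienol ether), and the tertiary, acyloxy-activated bromide then loses HBr to DBU across C5–CH2 (dehydrohalogenation) to give the Z alkene, the thermodynamic geometry of γ-benzylidene butenolides because the E isomer suffers A1,3 strain between the benzylidene aryl and the C4 aryl.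

Step 7
Reactants: 11 (Z)-5-(4-methoxybenzylidene)-4-(4-methoxyphenyl)furan-2(5H)-one
Product: 12 (Z)-5-(4-hydroxybenzylidene)-4-(4-hydroxyphenyl)furan-2(5H)-one (rubrolide E)
Conditions: BBr3 (excess), CH2Cl2, −78 °C to rt; H2O
Reagents that add atoms: none
Why: Lewis-acid cleavage of aryl methyl ethers by BBr3 (boron coordination to oxygen, then bromide attack on the methyl group) should spare the lactone and the enol-ester alkene, and any acid-mediated equilibration of the alkene can only favour the Z isomer.

Step 8
Reactants: 12 (Z)-5-(4-hydroxybenzylidene)-4-(4-hydroxyphenyl)furan-2(5H)-one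
Product: 13 (Z)-5-(3,5-dibromo-4-hydroxybenzylidene)-4-(3,5-dibromo-4-hydroxyphenyl)furan-2(5H)-one (rubrolide A)
Conditions: Br2 (4.1 equiv, added dropwise as a dilute solution), 1,4-dioxane/H2O, 0 °C to rt; aqueous Na2S2O3 wash
Reagents that add atoms: bromine, BrBr
Why: Electrophilic aromatic substitution on the two para-blocked phenols should take bromine at all four ortho positions well before the electron-poor C3 or the enol-ester alkene reacts, the slow addition of dilute bromine keeping its standing concentration low.

**Compound list**

1 | 3-(4-methoxyphenyl)propanoic acid | COc1ccc(CCC(=O)O)cc1 | starting material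
2 | 3-(4-methoxyphenyl)propanoyl chloride | COc1ccc(CCC(=O)Cl)cc1 | intermediate
3 | ethyl (triphenylphosphoranylidene)acetate | CCOC(=O)C=P(c1ccccc1)(c1ccccc1)c1ccccc1 | starting material
4 | (4-methoxybenzyl)ketene, 3-(4-methoxyphenyl)prop-1-en-1-one (formed in the flask, not isolated) | COc1ccc(CC=C=O)cc1 | intermediate
5 | ethyl 5-(4-methoxyphenyl)penta-2,3-dienoate (racemic) | CCOC(=O)C=C=CCc1ccc(OC)cc1 | intermediate
6 | 5-(4-methoxyphenyl)penta-2,3-dienoic acid (racemic) | OC(=O)C=C=CCc1ccc(OC)cc1 | intermediate
7 | 4-iodoanisole | COc1ccc(I)cc1 | starting material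
8 | 5-(4-methoxybenzyl)-4-(4-methoxyphenyl)furan-2(5H)-one (racemic) | O=C1C=C(c2ccc(OC)cc2)C(Cc2ccc(OC)cc2)O1 | intermediate
9 | tert-butyl{[5-(4-methoxybenzyl)-4-(4-methoxyphenyl)furan-2-yl]oxy}dimethylsilane | CC(C)(C)[Si](C)(C)Oc1cc(-c2ccc(OC)cc2)c(Cc2ccc(OC)cc2)o1 | intermediate
10 | 5-bromo-5-(4-methoxybenzyl)-4-(4-methoxyphenyl)furan-2(5H)-one (racemic; formed in the flask, not isolated) | O=C1C=C(c2ccc(OC)cc2)C(Br)(Cc2ccc(OC)cc2)O1 | intermediate
11 | (Z)-5-(4-methoxybenzylidene)-4-(4-methoxyphenyl)furan-2(5H)-one | O=C1C=C(c2ccc(OC)cc2)/C(=C/c2ccc(OC)cc2)O1 | intermediate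
12 | (Z)-5-(4-hydroxybenzylidene)-4-(4-hydroxyphenyl)furan-2(5H)-one (rubrolide E) | O=C1C=C(c2ccc(O)cc2)/C(=C/c2ccc(O)cc2)O1 | intermediate
13 | (Z)-5-(3,5-dibromo-4-hydroxybenzylidene)-4-(3,5-dibromo-4-hydroxyphenyl)furan-2(5H)-one (rubrolide A) | O=C1C=C(c2cc(Br)c(O)c(Br)c2)/C(=C/c2cc(Br)c(O)c(Br)c2)O1 | target

**Step count**

Total: 8 steps. Longest linear sequence: 8 steps (1 to 13); 3 and 7 are purchased partners.

**Steps most likely to fail**

Step 4. Aryl transfer may fail to keep pace with ring closure, so that silver- or palladium-promoted cycloisomerisation closes the lactone without the aryl group. The π-allyl complex may also lose a β-hydride from the benzylic CH2, or the product may be arylated a second time at C5. The fallback makes the same two bonds in two known operations and sets out from 6. Iodolactonisation with I2 in MeCN at rt closes O1–C5 and places iodine on C4, giving 4-iodo-5-(4-methoxybenzyl)furan-2(5H)-one F1. Suzuki–Miyaura coupling of F1 with 4-methoxyphenylboronic acid (Pd(PPh3)4, KF, toluene/H2O, 80 °C) then forms the C4–aryl bond and returns to the route at 8.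

Step 6. The bromonium source may attack C3 or an anisyl ring instead of C5, the silyl group may be lost before bromination, or the elimination may stall. The fallback sets out from 9 and uses oxygen instead of bromine. Oxidation with dimethyldioxirane in acetone at −78 °C should hydroxylate C5 to give 5-hydroxy-5-(4-methoxybenzyl)-4-(4-methoxyphenyl)furan-2(5H)-one F2. Acid-catalysed dehydration of F2 (catalytic p-TsOH, toluene, reflux with removal of water) through the acyloxy-stabilised cation should give the Z-benzylidene and returns to the route at 11.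

Step 8. Halogenation may run past the four ortho positions onto C3 or the exocyclic double bond, or stop short and leave partially brominated mixtures that are hard to separate. The fallback sets out from 8 and puts the bromine atoms on before the exocyclic alkene exists. BBr3 in CH2Cl2 should demethylate 8 to 5-(4-hydroxybenzyl)-4-(4-hydroxyphenyl)furan-2(5H)-one F3, and Br2 in aqueous 1,4-dioxane should then brominate the four ortho positions to give 5-(3,5-dibromo-4-hydroxybenzyl)-4-(3,5-dibromo-4-hydroxyphenyl)furan-2(5H)-one F4. TBSOTf (3.5 equiv) and Et3N should silylate both phenols and the lactone to 2-(tert-butyldimethylsilyloxy)-5-[3,5-dibromo-4-(tert-butyldimethylsilyloxy)benzyl]-4-[3,5-dibromo-4-(tert-butyldimethylsilyloxy)phenyl]furan F5. NBS at −78 °C should convert it into 5-bromo-5-[3,5-dibromo-4-(tert-butyldimethylsilyloxy)benzyl]-4-[3,5-dibromo-4-(tert-butyldimethylsilyloxy)phenyl]furan-2(5H)-one F6, which is not isolated. DBU should then eliminate HBr to (Z)-5-[3,5-dibromo-4-(tert-butyldimethylsilyloxy)benzylidene]-4-[3,5-dibromo-4-(tert-butyldimethylsilyloxy)phenyl]furan-2(5H)-one F7. TBAF buffered with AcOH in THF removes the two aryl silyl ethers, and the sequence comes back to the route at 13.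

**Further compounds**

F1 | step 4 | 4-iodo-5-(4-methoxybenzyl)furan-2(5H)-one (racemic) | O=C1C=C(I)C(Cc2ccc(OC)cc2)O1
F2 | step 6 | 5-hydroxy-5-(4-methoxybenzyl)-4-(4-methoxyphenyl)furan-2(5H)-one (racemic) | O=C1C=C(c2ccc(OC)cc2)C(O)(Cc2ccc(OC)cc2)O1
F3 | step 8 | 5-(4-hydroxybenzyl)-4-(4-hydroxyphenyl)furan-2(5H)-one (racemic) | O=C1C=C(c2ccc(O)cc2)C(Cc2ccc(O)cc2)O1
F4 | step 8 | 5-(3,5-dibromo-4-hydroxybenzyl)-4-(3,5-dibromo-4-hydroxyphenyl)furan-2(5H)-one (racemic) | O=C1C=C(c2cc(Br)c(O)c(Br)c2)C(Cc2cc(Br)c(O)c(Br)c2)O1
F5 | step 8 | 2-(tert-butyldimethylsilyloxy)-5-[3,5-dibromo-4-(tert-butyldimethylsilyloxy)benzyl]-4-[3,5-dibromo-4-(tert-butyldimethylsilyloxy)phenyl]furan | CC(C)(C)[Si](C)(C)Oc1cc(-c2cc(Br)c(O[Si](C)(C)C(C)(C)C)c(Br)c2)c(Cc2cc(Br)c(O[Si](C)(C)C(C)(C)C)c(Br)c2)o1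
F6 | step 8 | 5-bromo-5-[3,5-dibromo-4-(tert-butyldimethylsilyloxy)benzyl]-4-[3,5-dibromo-4-(tert-butyldimethylsilyloxy)phenyl]furan-2(5H)-one (racemic, not isolated) | O=C1C=C(c2cc(Br)c(O[Si](C)(C)C(C)(C)C)c(Br)c2)C(Br)(Cc2cc(Br)c(O[Si](C)(C)C(C)(C)C)c(Br)c2)O1
F7 | step 8 | (Z)-5-[3,5-dibromo-4-(tert-butyldimethylsilyloxy)benzylidene]-4-[3,5-dibromo-4-(tert-butyldimethylsilyloxy)phenyl]furan-2(5H)-one | O=C1C=C(c2cc(Br)c(O[Si](C)(C)C(C)(C)C)c(Br)c2)/C(=C/c2cc(Br)c(O[Si](C)(C)C(C)(C)C)c(Br)c2)O1
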